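**Plan**

1. Numbering: lactone ring O1, C2 (C=O), C3 (=CH2), C4 (CO2H), C5 (chain C1′–C15′). Cuts: the exocyclic C3=CH2 bond (made last), the lactone O1–C2 acyl bond, C3–C4 and C5–C1′ (both made in one operation), and C12′–C13′ (epoxide opening).
2. Enabling feature: O1–C5–C4–CO2H is a β-hydroxy acid (malic acid) unit. Closed with pivalaldehyde into a six-membered 1,3-dioxin-4-one ring, C5 becomes the β-carbon of a vinylogous carbonate and C4 its enolate carbon.
3. Forward: the chain iodide comes from 12-bromododec-1-ene and (S)-propylene oxide, and the (R)-dioxinone from L-malic acid. The cuprate of the chain adds to C5 and the enolate is alkylated at C4 with tert-butyl bromoacetate (three components, one flask).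
4. Aqueous acid then removes the acetal, the tert-butyl ester and the silyl ether, and the hydroxy diacid closes to the five-membered lactone ring. Methylenation at C3 ends the route.
5. Stereochemistry: C14′ comes from (S)-propylene oxide. C2 of L-malic acid fixes the acetal carbon and is then erased; the chain enters trans to tert-butyl (C5), and alkylation anti to the chain sets C4, which is the cis relation on the lactone.

Key step: step 8

**Step 1**
Reactants: 1 12-bromododec-1-ene; 2 (S)-2-methyloxirane
Product: 4 (2S)-pentadec-14-en-2-ol, via dodec-11-enylmagnesium bromide 3 (not isolated)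
Conditions: Mg, THF, 40 °C; then CuBr·SMe2 (10 mol%), 2, −30 → 0 °C; aq. NH4Cl
Reagents that add atoms: none
Why: Copper-catalysed Grignard opening of a terminal epoxide is an SN2 attack at the CH2 carbon, so the stereocentre of 2 is untouched and C14′ should be S.

**Step 2**
Reactants: 4 (2S)-pentadec-14-en-2-ol
Product: 5 tert-butyl(dimethyl)[(2S)-pentadec-14-en-2-yloxy]silane
Conditions: TBSCl, imidazole, DMF, 23 °C
Reagents that add atoms: tert-butyldimethylsilyl chloride, CC(C)(C)[Si](C)(C)Cl
Why: Silyl ether protection of a secondary alcohol; the ether should survive organolithium and cuprate chemistry and fall off in the acid step 9.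

**Step 3**
Reactants: 5 tert-butyl(dimethyl)[(2S)-pentadec-14-en-2-yloxy]silane
Product: 7 tert-butyl[(2S)-15-iodopentadecan-2-yloxy]dimethylsilane, via the terminal alkylzirconocene chloride 6 (not isolated)
Conditions: Cp2Zr(H)Cl, THF, 23 °C; then I2, 0 °C
Reagents that add atoms: iodine, [I][I]
Why: Hydrozirconation–halogenation: zirconium goes to the terminal carbon (anti-Markovnikov) and iodinolysis of the C–Zr bond should give the primary iodide.

**Step 4**
Reactants: 8 (S)-malic acid
Product: 10 (3S)-4-(benzyloxy)-3-hydroxy-4-oxobutanoic acid, via O-trifluoroacetylmalic anhydride 9 (not isolated)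
Conditions: (CF3CO)2O, 0 → 23 °C; evaporate; BnOH, 23 °C; aqueous work-up
Reagents that add atoms: benzyl alcohol, OCc1ccccc1
Why: Cyclic anhydride formation and regioselective alcoholysis: benzyl alcohol should open the anhydride at the more electrophilic carbonyl next to the oxygen-bearing carbon, leaving the CH2CO2H acid free; the trifluoroacetate is lost on work-up and the stereocentre is not touched.

**Step 5**
Reactants: 10 (3S)-4-(benzyloxy)-3-hydroxy-4-oxobutanoic acid; 11 2,2-dimethylpropanal
Product: 12 benzyl (2R,6S)-2-tert-butyl-4-oxo-1,3-dioxane-6-carboxylate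
Conditions: TsOH·H2O (cat.), CH2Cl2, reflux, azeotropic removal of water; crystallisation of the cis isomer
Reagents that add atoms: none
Why: Acid-catalysed acetalisation of a β-hydroxy acid to a 1,3-dioxan-4-one under equilibrating conditions should place tert-butyl and ester both equatorial (cis), so the S centre of malic acid fixes the new acetal carbon as R.

**Step 6**
Reactants: 12 benzyl (2R,6S)-2-tert-butyl-4-oxo-1,3-dioxane-6-carboxylate
Product: 13 (2R,6S)-2-tert-butyl-4-oxo-1,3-dioxane-6-carboxylic acid
Conditions: H2 (1 atm), Pd/C (10 wt% Pd), EtOAc, 23 °C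
Reagents that add atoms: none
Why: Hydrogenolysis of the benzyl ester; the acetal and the acylal should be inert to neutral hydrogenation.

**Step 7**
Reactants: 13 (2R,6S)-2-tert-butyl-4-oxo-1,3-dioxane-6-carboxylic acid
Product: 15 (2R)-2-tert-butyl-2H,4H-1,3-dioxin-4-one, via the 6-acetoxy dioxanone 14 (not isolated)
Conditions: Pb(OAc)4, Cu(OAc)2 (cat.), pyridine, benzene, 80 °C; then DBU, CH2Cl2, 0 °C
Reagents that add atoms: none
Why: Oxidative decarboxylation of an α-alkoxy acid (C6 radical, then oxocarbenium ion trapped by acetate) followed by base-induced β-elimination of acetic acid should give the enone; the old carbinol centre is erased on purpose while the acetal carbon keeps the chirality (self-regeneration of a stereocentre).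

**Step 8**
Reactants: 7 tert-butyl[(2S)-15-iodopentadecan-2-yloxy]dimethylsilane; 15 (2R)-2-tert-butyl-2H,4H-1,3-dioxin-4-one; 16 tert-butyl bromoacetate
Product: 20 tert-butyl 2-[(2R,5S,6S)-2-tert-butyl-6-[(14S)-14-{[tert-butyl(dimethyl)silyl]oxy}pentadecyl]-4-oxo-1,3-dioxan-5-yl]acetate, via the alkyllithium 17 (not isolated), via the lithium dialkylcuprate 18 (not isolated), via the lithium enolate 19 (not isolated)
Conditions: 7 (2.2 equiv), t-BuLi (4.4 equiv), Et2O/pentane, −78 °C; CuBr·SMe2 (1.1 equiv), −40 °C; 15 (1.0 equiv), THF, −78 °C; then 16 (3 equiv), DMPU, −78 → −40 °C; aq. NH4Cl/NH3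
Reagents that add atoms: none
Why: The lithium dialkylcuprate adds 1,4 to the vinylogous carbonate (π-complex, β-cuprate of trivalent copper, reductive elimination) and forms the C5–C1′ bond at C6 of the dioxinone, and the lithium enolate so released is alkylated in the same flask at C5 of that ring (the later C4) by SN2 displacement of bromide. The closest known reaction type is tandem conjugate addition–enolate alkylation (three-component coupling), both halves of which are established on this ring class: cuprate additions to 2-tert-butyl-1,3-dioxin-4-ones and alkylations of 2-tert-butyl-1,3-dioxan-4-one enolates. No ring is closed in this step; the six-membered acetal ring is kept and is exchanged for the five-membered lactone only in step 9. The new centre at C6 is controlled by the acetal carbon: the ring is a sofa with tert-butyl pseudo-equatorial and the cuprate should enter on the face of the acetal hydrogen, trans to tert-butyl (6S). The new centre at C5 is controlled by C6: the electrophile should approach anti to the axial chain (5S, 5,6-trans), which becomes the cis relation after the ring switch. The step needs 1,4- over 1,2-addition, secured by the soft cuprate and the poorly electrophilic acylal carbonyl, and alkylation faster than β-elimination of the ring oxygen, secured by holding the enolate at or below −40 °C and using a reactive α-bromo ester with DMPU.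

**Step 9**
Reactants: 20 tert-butyl 2-[(2R,5S,6S)-2-tert-butyl-6-[(14S)-14-{[tert-butyl(dimethyl)silyl]oxy}pentadecyl]-4-oxo-1,3-dioxan-5-yl]acetate
Product: 22 (2S,3S)-2-[(14S)-14-hydroxypentadecyl]-5-oxooxolane-3-carboxylic acid, via the open dihydroxy diacid 21 (not isolated)
Conditions: CF3CO2H/H2O (9:1), 23 °C; evaporate; brief aq. NaHCO3, then dilute aq. HCl
Reagents that add atoms: none
Why: Aqueous acid should hydrolyse the acylal, cleave the tert-butyl ester and the silyl ether, and let the freed C5 hydroxyl close onto the CH2CO2H arm (5-exo-trig lactonisation; the C4 acid could only give a β-lactone); no stereocentre is touched, so the 5,6-trans dioxanone gives the cis lactone.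

**Step 10**
Reactants: 22 (2S,3S)-2-[(14S)-14-hydroxypentadecyl]-5-oxooxolane-3-carboxylic acid
Product: 24 (2S,3S)-2-[(14S)-14-hydroxypentadecyl]-4-methylidene-5-oxooxolane-3-carboxylic acid, via the C3-carboxylated lactone 23 (not isolated)
Conditions: MeOMgOCO2Me (in DMF), 135 °C; cold aq. HCl; then 37% aq. CH2O, PhNHMe, NaOAc, AcOH, 23 °C
Reagents that add atoms: formaldehyde, C=O
Why: Carboxylation of the lactone α-carbon with methyl magnesium carbonate gives a chelated malonic half-acid, which should undergo decarboxylative Mannich methylenation; the C4 acid is a carboxylate throughout, which protects C4–H from enolisation, and no stereocentre is formed.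

**Compound list**

1 | 12-bromododec-1-ene | C=CCCCCCCCCCCBr | starting material
2 | (S)-2-methyloxirane | C[C@H]1CO1 | starting material
3 | dodec-11-enylmagnesium bromide | C=CCCCCCCCCCC[Mg]Br | intermediate
4 | (2S)-pentadec-14-en-2-ol | C=CCCCCCCCCCCC[C@H](C)O | intermediate
5 | tert-butyl(dimethyl)[(2S)-pentadec-14-en-2-yloxy]silane | C=CCCCCCCCCCCC[C@H](C)O[Si](C)(C)C(C)(C)C | intermediate
6 | chlorobis(cyclopentadienyl)[(14S)-14-{[tert-butyl(dimethyl)silyl]oxy}pentadecyl]zirconium | Cl[Zr](C1C=CC=C1)(C1C=CC=C1)CCCCCCCCCCCCC[C@H](C)O[Si](C)(C)C(C)(C)C | intermediate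
7 | tert-butyl[(2S)-15-iodopentadecan-2-yloxy]dimethylsilane | ICCCCCCCCCCCCC[C@H](C)O[Si](C)(C)C(C)(C)C | intermediate
8 | (S)-malic acid | O[C@@H](CC(=O)O)C(=O)O | starting material
9 | (S)-2-(trifluoroacetoxy)succinic anhydride | FC(F)(F)C(=O)O[C@H]1CC(=O)OC1=O | intermediate
10 | (3S)-4-(benzyloxy)-3-hydroxy-4-oxobutanoic acid | O[C@@H](CC(=O)O)C(=O)OCc1ccccc1 | intermediate
11 | 2,2-dimethylpropanal (pivalaldehyde) | CC(C)(C)C=O | starting material
12 | benzyl (2R,6S)-2-tert-butyl-4-oxo-1,3-dioxane-6-carboxylate | CC(C)(C)[C@@H]1O[C@H](C(=O)OCc2ccccc2)CC(=O)O1 | intermediate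
13 | (2R,6S)-2-tert-butyl-4-oxo-1,3-dioxane-6-carboxylic acid | CC(C)(C)[C@@H]1O[C@H](C(=O)O)CC(=O)O1 | intermediate
14 | (2R)-2-tert-butyl-4-oxo-1,3-dioxan-6-yl acetate (both C6 epimers) | CC(C)(C)[C@@H]1OC(OC(C)=O)CC(=O)O1 | intermediate
15 | (2R)-2-tert-butyl-2H,4H-1,3-dioxin-4-one | CC(C)(C)[C@@H]1OC=CC(=O)O1 | intermediate
16 | tert-butyl bromoacetate | CC(C)(C)OC(=O)CBr | starting material
17 | [(14S)-14-{[tert-butyl(dimethyl)silyl]oxy}pentadecyl]lithium | [Li]CCCCCCCCCCCCC[C@H](C)O[Si](C)(C)C(C)(C)C | intermediate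
18 | lithium bis[(14S)-14-{[tert-butyl(dimethyl)silyl]oxy}pentadecyl]cuprate | [Li+].CC(C)(C)[Si](C)(C)O[C@@H](C)CCCCCCCCCCCCC[Cu-]CCCCCCCCCCCCC[C@H](C)O[Si](C)(C)C(C)(C)C | intermediate
19 | lithium (2R,6S)-2-tert-butyl-6-[(14S)-14-{[tert-butyl(dimethyl)silyl]oxy}pentadecyl]-6H-1,3-dioxin-4-olate | [Li+].CC(C)(C)[C@@H]1O[C@@H](CCCCCCCCCCCCC[C@H](C)O[Si](C)(C)C(C)(C)C)C=C([O-])O1 | intermediate
20 | tert-butyl 2-[(2R,5S,6S)-2-tert-butyl-6-[(14S)-14-{[tert-butyl(dimethyl)silyl]oxy}pentadecyl]-4-oxo-1,3-dioxan-5-yl]acetate | CC(C)(C)[C@@H]1O[C@@H](CCCCCCCCCCCCC[C@H](C)O[Si](C)(C)C(C)(C)C)[C@H](CC(=O)OC(C)(C)C)C(=O)O1 | intermediate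
21 | (2S)-2-[(1S,15S)-1,15-dihydroxyhexadecyl]butanedioic acid | O[C@@H](CCCCCCCCCCCCC[C@H](C)O)[C@H](CC(=O)O)C(=O)O | intermediate
22 | (2S,3S)-2-[(14S)-14-hydroxypentadecyl]-5-oxooxolane-3-carboxylic acid | C1C(=O)O[C@@H](CCCCCCCCCCCCC[C@H](C)O)[C@H]1C(=O)O | intermediate
23 | (4S,5S)-5-[(14S)-14-hydroxypentadecyl]-2-oxooxolane-3,4-dicarboxylic acid (C3 epimers) | OC(=O)C1C(=O)O[C@@H](CCCCCCCCCCCCC[C@H](C)O)[C@H]1C(=O)O | intermediate
24 | (2S,3S)-2-[(14S)-14-hydroxypentadecyl]-4-methylidene-5-oxooxolane-3-carboxylic acid | C=C1C(=O)O[C@@H](CCCCCCCCCCCCC[C@H](C)O)[C@H]1C(=O)O | target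

**Step count and risks**

Total: 10 steps. Longest linear sequence: 7 steps (steps 4–10, from (S)-malic acid); the chain arm takes 3 steps before the convergence in step 8.

Steps most likely to fail:

1. Step 8. The enolate formed in the presence of copper species may lose the ring oxygen by β-elimination or stay unalkylated, and the cuprate may not discriminate the two faces of the enone cleanly. The fallback sets out from 13, uses 7 and 16, bypasses steps 7 and 8 and comes back at 20. Compound 13 is esterified with N-hydroxyphthalimide (N,N′-diisopropylcarbodiimide, CH2Cl2) to the redox-active ester 1,3-dioxoisoindol-2-yl (2R,6S)-2-tert-butyl-4-oxo-1,3-dioxane-6-carboxylate F1. Compound 7 is converted through the alkyllithium 17 (t-BuLi, then ZnCl2, 0.5 equiv) into bis[(14S)-14-{[tert-butyl(dimethyl)silyl]oxy}pentadecyl]zinc F2. Nickel-catalysed decarboxylative alkyl–alkyl coupling of F1 with F2 (NiCl2·glyme, 4,4′-di-tert-butyl-2,2′-bipyridine, THF/DMF, 23 °C) makes the same C5–C1′ bond through the C6 radical. This radical should be captured on its axial face, trans to tert-butyl, as α-alkoxy radicals in six-membered rings usually are, to give (2R,6S)-2-tert-butyl-6-[(14S)-14-{[tert-butyl(dimethyl)silyl]oxy}pentadecyl]-1,3-dioxan-4-one F3. Deprotonation (LiN(i-Pr)2, THF, −78 °C) gives enolate 19 free of copper, and alkylation with 16 anti to the chain returns 20.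

2. Step 7. Over-oxidation, loss of the acid-labile acetal or incomplete elimination may leave too little enone. The fallback sets out from 11 and comes back at 15. Commercial 5-(methoxymethylidene)-2,2-dimethyl-1,3-dioxane-4,6-dione F4 is hydrolysed (dilute aq. HCl) to 5-(hydroxymethylidene)-2,2-dimethyl-1,3-dioxane-4,6-dione F5. Thermolysis of F5 in toluene at 110 °C releases formylketene F6, which is trapped by 11 in a hetero-Diels–Alder reaction to racemic 2-tert-butyl-2H,4H-1,3-dioxin-4-one F7. Preparative chromatography on a chiral phase (cellulose triacetate) separates the enantiomers and delivers 15; the chirality then comes from the resolution instead of from malic acid.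

3. Step 10. Carboxylation at C3 may be slow, the material may break down at 135 °C, or the cis acid may epimerise at C4 under the hot basic conditions. The fallback sets out from 22 and comes back at 24. Compound 22 is deprotonated at −78 °C (LiN(SiMe3)2, 3.3 equiv, THF) to the trilithium carboxylate–alkoxide–enolate F8. F8 is aminomethylated at C3 with dimethyl(methylidene)ammonium iodide to the Mannich base (2S,3S)-4-[(dimethylamino)methyl]-2-[(14S)-14-hydroxypentadecyl]-5-oxooxolane-3-carboxylic acid F9. N-Methylation (MeI, MeOH) gives the trimethylammonium carboxylate F10, and elimination (aq. NaHCO3, 23 °C) gives 24.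

**Further compounds**

F1 | step 8 | 1,3-dioxoisoindol-2-yl (2R,6S)-2-tert-butyl-4-oxo-1,3-dioxane-6-carboxylate | CC(C)(C)[C@@H]1O[C@H](C(=O)ON2C(=O)c3ccccc3C2=O)CC(=O)O1
F2 | step 8 | bis[(14S)-14-{[tert-butyl(dimethyl)silyl]oxy}pentadecyl]zinc | CC(C)(C)[Si](C)(C)O[C@@H](C)CCCCCCCCCCCCC[Zn]CCCCCCCCCCCCC[C@H](C)O[Si](C)(C)C(C)(C)C
F3 | step 8 | (2R,6S)-2-tert-butyl-6-[(14S)-14-{[tert-butyl(dimethyl)silyl]oxy}pentadecyl]-1,3-dioxan-4-one | CC(C)(C)[C@@H]1O[C@@H](CCCCCCCCCCCCC[C@H](C)O[Si](C)(C)C(C)(C)C)CC(=O)O1
F4 | step 7 | 5-(methoxymethylidene)-2,2-dimethyl-1,3-dioxane-4,6-dione | COC=C1C(=O)OC(C)(C)OC1=O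
F5 | step 7 | 5-(hydroxymethylidene)-2,2-dimethyl-1,3-dioxane-4,6-dione | OC=C1C(=O)OC(C)(C)OC1=O
F6 | step 7 | formylketene (3-oxoprop-1-en-1-one) | O=CC=C=O
F7 | step 7 | racemic 2-tert-butyl-2H,4H-1,3-dioxin-4-one | CC(C)(C)C1OC=CC(=O)O1
F8 | step 10 | trilithium salt of 22 (carboxylate, C14′ alkoxide, lactone enolate) | [Li+].[Li+].[Li+].C1=C([O-])O[C@@H](CCCCCCCCCCCCC[C@H](C)[O-])[C@H]1C(=O)[O-]
F9 | step 10 | (2S,3S)-4-[(dimethylamino)methyl]-2-[(14S)-14-hydroxypentadecyl]-5-oxooxolane-3-carboxylic acid (C4 epimers) | CN(C)CC1C(=O)O[C@@H](CCCCCCCCCCCCC[C@H](C)O)[C@H]1C(=O)O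
F10 | step 10 | (2S,3S)-2-[(14S)-14-hydroxypentadecyl]-5-oxo-4-[(trimethylazaniumyl)methyl]oxolane-3-carboxylate (C4 epimers) | C[N+](C)(C)CC1C(=O)O[C@@H](CCCCCCCCCCCCC[C@H](C)O)[C@H]1C(=O)[O-]
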